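**Retrosynthetic overview**

1. Sanggenol C (19) comes from its 5,7-bis-MOM ether 18 by acidic methanolysis.
2. Ring C is the only ring that is built and it is closed last, at the O1–C2 bond. C2 is benzylic to ring B and para to the C4' oxygen, so it can become the exocyclic carbon of a para-quinone methide of ring B; O1, the oxygen on C8a of ring A, adds to it. The precursor is benzylic acetate 14.
3. 14 comes from a C2–C3 disconnection: a chiral boron aldol of the ring-A α-silyloxy ketone 7 with the ring-B aldehyde 11. Only C3 has to be set there; C2 is set at ring closure.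
4. 7 comes from 2,4,6-trihydroxyacetophenone (C-prenylation, MOM on the later C5/C7 oxygens, α-hydroxylation, silylation); 11 comes from 4-hydroxybenzaldehyde (ortho C-geranylation, silylation).
5. The C8a and C4' phenols travel as TBS ethers so that one fluoride charge frees both, and the C5 and C7 oxygens stay as MOM ethers so that only O1 can close the ring.

Key step: step 9

Assumption: the Z-enol diisopinocampheylborinate of 7 is taken to follow the same chair transition state and aldehyde-face sense as Ipc allylboration, so that (+)-Ipc2BOTf (from (+)-Ipc2BH, i.e. (–)-α-pinene) gives the (2R,3S)-syn adduct; if the first run shows the opposite sense, (–)-Ipc2BOTf is used with no other change.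

**Route**

Step 1
Reactants: 1 2,4,6-trihydroxyacetophenone; 2 prenyl bromide
Product: 3 1-[2,4,6-trihydroxy-3-(3-methylbut-2-en-1-yl)phenyl]ethan-1-one
Conditions: DBU (1.1 equiv), THF, 0 °C → rt
Reagents that add atoms: none
Why: Base-mediated C-alkylation of the acylphloroglucinol (ambident phenoxide reacting at ring carbon, SN2 on the allylic bromide); C3 and C5 are equivalent and one equivalent of bromide limits dialkylation.

Step 2
Reactants: 3 1-[2,4,6-trihydroxy-3-prenylphenyl]ethan-1-one
Product: 4 1-[2-hydroxy-4,6-bis(methoxymethoxy)-3-(3-methylbut-2-en-1-yl)phenyl]ethan-1-one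
Conditions: MOMCl (2.2 equiv), iPr2NEt, CH2Cl2, 0 °C → rt
Reagents that add atoms: chloromethyl methyl ether, COCCl
Why: Williamson-type O-alkylation (MOM acetal formation) of the two more accessible phenols; the 2-OH is hydrogen-bonded to the ketone and flanked by the prenyl group, so it should stay free.

Step 3
Reactants: 4 1-[2-hydroxy-4,6-bis(methoxymethoxy)-3-prenylphenyl]ethan-1-one
Product: 6 2-hydroxy-1-[2-hydroxy-4,6-bis(methoxymethoxy)-3-prenylphenyl]ethan-1-one, via dipotassium phenoxide-enolate 5 (not isolated)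
Conditions: KHMDS (2.4 equiv), THF, –78 → –40 °C; trans-2-(phenylsulfonyl)-3-phenyloxaziridine, –78 °C; AcOH
Reagents that add atoms: trans-2-(phenylsulfonyl)-3-phenyloxaziridine, O=S(=O)(c1ccccc1)N1OC1c1ccccc1
Why: Davis enolate oxidation: the phenoxide-enolate dianion is hydroxylated at carbon by the electrophilic N-sulfonyloxaziridine, which leaves the isolated alkenes untouched; keeping the phenol as its phenoxide avoids an aryl-O to enolate-O silyl shift that a silylated phenol could undergo.

Step 4
Reactants: 6 2-hydroxy-1-[2-hydroxy-4,6-bis(methoxymethoxy)-3-prenylphenyl]ethan-1-one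
Product: 7 2-(tert-butyldimethylsilyloxy)-1-[2-(tert-butyldimethylsilyloxy)-4,6-bis(methoxymethoxy)-3-prenylphenyl]ethan-1-one
Conditions: TBSOTf (2.5 equiv), 2,6-lutidine, CH2Cl2, –40 → 0 °C
Reagents that add atoms: tert-butyldimethylsilyl trifluoromethanesulfonate, CC(C)(C)[Si](C)(C)OS(=O)(=O)C(F)(F)F
Why: Silyl triflate silylation of the primary alcohol and of the chelated phenol in one operation; 2,6-lutidine is too weak a base to give the silyl enol ether, and the phenol must be capped because it would otherwise consume the boron triflate in step 7 and be acetylated in step 8.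

Step 5
Reactants: 8 4-hydroxybenzaldehyde; 9 geranyl bromide
Product: 10 3-[(2E)-3,7-dimethylocta-2,6-dien-1-yl]-4-hydroxybenzaldehyde
Conditions: KOH (10% aq), rt
Reagents that add atoms: none
Why: ortho C-alkylation of the phenoxide in water (SN2 on the allylic bromide, E geometry retained); the protic medium solvates the oxygen and favours C- over O-alkylation, and the para position is blocked; a modest yield is expected and is accepted at this first step.

Step 6
Reactants: 10 3-geranyl-4-hydroxybenzaldehyde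
Product: 11 4-(tert-butyldimethylsilyloxy)-3-[(2E)-3,7-dimethylocta-2,6-dien-1-yl]benzaldehyde
Conditions: TBSCl, imidazole, DMF, rt
Reagents that add atoms: tert-butyldimethylsilyl chloride, CC(C)(C)[Si](C)(C)Cl
Why: Standard imidazole-promoted silylation of an unhindered, non-chelated phenol.

Step 7
Reactants: 7 2-(tert-butyldimethylsilyloxy)-1-[2-(tert-butyldimethylsilyloxy)-4,6-bis(methoxymethoxy)-3-prenylphenyl]ethan-1-one; 11 4-(tert-butyldimethylsilyloxy)-3-geranylbenzaldehyde
Product: 13 (2R,3S)-2-(tert-butyldimethylsilyloxy)-3-[4-(tert-butyldimethylsilyloxy)-3-geranylphenyl]-3-hydroxy-1-[2-(tert-butyldimethylsilyloxy)-4,6-bis(methoxymethoxy)-3-prenylphenyl]propan-1-one, via (Z)-enol diisopinocampheylborinate 12 (not isolated)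
Conditions: (+)-Ipc2BOTf, iPr2NEt, CH2Cl2, –78 → 0 °C; 11, –78 → –20 °C; then H2O2, pH 7 buffer, MeOH, 0 °C
Reagents that add atoms: none
Why: Paterson boron aldol: the Z-enol borinate (OTBS cis to OB, as expected for an aryl α-oxy ketone) should react through a chair Zimmerman–Traxler transition state to give the 2,3-syn adduct, the Ipc ligands choosing the enolate face so that C2 (the later C3 of the flavanonol) is R; C3 of 13 is S in the syn isomer but need not be pure, since any epimer at this centre with the same C2 configuration converges in step 9.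

Step 8
Reactants: 13 (2R,3S)-syn aldol adduct
Product: 14 (2R,3S)-3-acetoxy-2-(tert-butyldimethylsilyloxy)-3-[4-(tert-butyldimethylsilyloxy)-3-geranylphenyl]-1-[2-(tert-butyldimethylsilyloxy)-4,6-bis(methoxymethoxy)-3-prenylphenyl]propan-1-one
Conditions: Ac2O, pyridine, DMAP (cat.), CH2Cl2, 0 °C → rt
Reagents that add atoms: acetic anhydride, CC(=O)OC(C)=O
Why: DMAP-catalysed acylation of the only free hydroxyl; the acetate blocks retro-aldol cleavage and serves as the leaving group of the key step, and no stereocentre is touched.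

Step 9
Reactants: 14 (2R,3S)-3-acetoxy-2-(tert-butyldimethylsilyloxy)-1,3-diarylpropan-1-one
Product: 18 (2R,3R)-3-hydroxy-2-(3-geranyl-4-hydroxyphenyl)-5,7-bis(methoxymethoxy)-8-prenylchroman-4-one, via bis-phenol acetate 15 (not isolated), via para-quinone methide 16 (not isolated), via 3-O-TBS dihydroflavonol 17 (not isolated)
Conditions: TBAF (2.2 equiv), AcOH (1.1 equiv), THF, –40 → 0 °C, Ar; then HF·pyridine, pyridine, 0 °C → rt
Reagents that add atoms: none
Why: Proposed new method: fluoride should cleave the two aryl silyl ethers far faster than the secondary alkyl one, the C4' phenoxide then expels the para-benzylic acetate (1,6-elimination) to give quinone methide 16, the C8a phenoxide adds to its exocyclic carbon C2 (intramolecular oxa-1,6-addition) with re-aromatisation of ring B, and HF·pyridine finally removes the C3 silyl group. The closest known reaction types are fluoride-triggered 1,6-eliminations of 4-silyloxybenzyl esters to para-quinone methides that are trapped by a tethered oxygen nucleophile, the addition of phenols to β-oxygenated quinone methides of lignin models, and the C2 epimerisation of 4'-hydroxyflavanones through the ring-opened quinone methide, of which this closure is the reverse. Ring C is closed at the O1–C2 bond in a 6-exo-trig mode, because the C2=C1' double bond of 16 lies outside the new ring. The new centre C2 is controlled by C3: in a chair-like transition state the quinone methide arm and the OTBS group both sit pseudo-equatorial, which gives the 2,3-trans (2R,3R) product, and since the addition is reversible while the C4' phenoxide is present, any cis isomer can return to 16 and end as the more stable trans isomer; as C2 is planar in 16, both benzylic epimers of 14 give the same product. The step needs O1 to be the only nucleophile, which the MOM ethers on the C5 and C7 oxygens secure, and it needs ring closure to outrun loss of the C3 proton from 16 and E1cB loss of acetate from 14, which the half-buffered medium, the low temperature and the proximity of the C8a phenoxide should favour.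

Step 10
Reactants: 18 (2R,3R)-5,7-bis-O-(methoxymethyl) dihydroflavonol
Product: 19 sanggenol C, (2R,3R)-3,5,7-trihydroxy-2-(3-geranyl-4-hydroxyphenyl)-8-prenylchroman-4-one
Conditions: HCl (1.25 M in MeOH), 0 → 35 °C
Reagents that add atoms: none
Why: Acid-catalysed transacetalisation (methanolysis) of the two aryl MOM acetals; mild acid and low temperature are chosen so that the prenyl and geranyl chains do not cyclise onto the neighbouring phenols, and neither C2 nor C3 is expected to epimerise away from the stable trans arrangement.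

**Compound list**

1 | 2,4,6-trihydroxyacetophenone | CC(=O)c1c(O)cc(O)cc1O | starting material
2 | prenyl bromide | CC(C)=CCBr | starting material
3 | 1-[2,4,6-trihydroxy-3-(3-methylbut-2-en-1-yl)phenyl]ethan-1-one | CC(=O)c1c(O)cc(O)c(CC=C(C)C)c1O | intermediate
4 | 1-[2-hydroxy-4,6-bis(methoxymethoxy)-3-prenylphenyl]ethan-1-one | CC(=O)c1c(O)c(CC=C(C)C)c(OCOC)cc1OCOC | intermediate
5 | dipotassium phenoxide-enolate of 4 (not isolated) | [K+].[K+].C=C([O-])c1c([O-])c(CC=C(C)C)c(OCOC)cc1OCOC | intermediate
6 | 2-hydroxy-1-[2-hydroxy-4,6-bis(methoxymethoxy)-3-prenylphenyl]ethan-1-one | OCC(=O)c1c(O)c(CC=C(C)C)c(OCOC)cc1OCOC | intermediate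
7 | 2-(TBS-oxy)-1-[2-(TBS-oxy)-4,6-bis(methoxymethoxy)-3-prenylphenyl]ethan-1-one | CC(C)(C)[Si](C)(C)OCC(=O)c1c(O[Si](C)(C)C(C)(C)C)c(CC=C(C)C)c(OCOC)cc1OCOC | intermediate
8 | 4-hydroxybenzaldehyde | O=Cc1ccc(O)cc1 | starting material
9 | geranyl bromide | BrC/C=C(\C)CCC=C(C)C | starting material
10 | 3-geranyl-4-hydroxybenzaldehyde | O=Cc1ccc(O)c(C/C=C(\C)CCC=C(C)C)c1 | intermediate
11 | 4-(TBS-oxy)-3-geranylbenzaldehyde | O=Cc1ccc(O[Si](C)(C)C(C)(C)C)c(C/C=C(\C)CCC=C(C)C)c1 | intermediate
12 | (Z)-enol diisopinocampheylborinate of 7 (not isolated) | CC(C)(C)[Si](C)(C)O/C=C(\OB([C@H]1C[C@H]2C[C@@H]([C@@H]1C)C2(C)C)[C@H]1C[C@H]2C[C@@H]([C@@H]1C)C2(C)C)c1c(O[Si](C)(C)C(C)(C)C)c(CC=C(C)C)c(OCOC)cc1OCOC | intermediate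
13 | (2R,3S)-syn aldol adduct (2-OTBS, 3-OH; ring B 4-OTBS, 3-geranyl; ring A 2-OTBS, 4,6-bis-OMOM, 3-prenyl) | c1c(C/C=C(\C)CCC=C(C)C)c(O[Si](C)(C)C(C)(C)C)ccc1[C@H](O)[C@@H](O[Si](C)(C)C(C)(C)C)C(=O)c1c(O[Si](C)(C)C(C)(C)C)c(CC=C(C)C)c(OCOC)cc1OCOC | intermediate
14 | (2R,3S)-3-acetate of 13 (key-step precursor) | c1c(C/C=C(\C)CCC=C(C)C)c(O[Si](C)(C)C(C)(C)C)ccc1[C@H](OC(C)=O)[C@@H](O[Si](C)(C)C(C)(C)C)C(=O)c1c(O[Si](C)(C)C(C)(C)C)c(CC=C(C)C)c(OCOC)cc1OCOC | intermediate
15 | bis-phenol acetate: 14 with both aryl silyl ethers cleaved (not isolated) | c1c(C/C=C(\C)CCC=C(C)C)c(O)ccc1[C@H](OC(C)=O)[C@@H](O[Si](C)(C)C(C)(C)C)C(=O)c1c(O)c(CC=C(C)C)c(OCOC)cc1OCOC | intermediate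
16 | para-quinone methide, (2R)-2-(TBS-oxy)-3-(3-geranyl-4-oxocyclohexa-2,5-dien-1-ylidene)-1-[2-hydroxy-4,6-bis(methoxymethoxy)-3-prenylphenyl]propan-1-one (not isolated) | O=C1C=CC(=C[C@@H](O[Si](C)(C)C(C)(C)C)C(=O)c2c(O)c(CC=C(C)C)c(OCOC)cc2OCOC)C=C1C/C=C(\C)CCC=C(C)C | intermediate
17 | (2R,3R)-3-(TBS-oxy)-2-(3-geranyl-4-hydroxyphenyl)-5,7-bis(methoxymethoxy)-8-prenylchroman-4-one (not isolated) | c1c(C/C=C(\C)CCC=C(C)C)c(O)ccc1[C@H]2Oc3c(CC=C(C)C)c(OCOC)cc(OCOC)c3C(=O)[C@@H]2O[Si](C)(C)C(C)(C)C | intermediate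
18 | (2R,3R)-3-hydroxy-2-(3-geranyl-4-hydroxyphenyl)-5,7-bis(methoxymethoxy)-8-prenylchroman-4-one | c1c(C/C=C(\C)CCC=C(C)C)c(O)ccc1[C@H]2Oc3c(CC=C(C)C)c(OCOC)cc(OCOC)c3C(=O)[C@@H]2O | intermediate
19 | sanggenol C | CC(C)=CCC/C(C)=C/Cc1cc([C@H]2Oc3c(CC=C(C)C)c(O)cc(O)c3C(=O)[C@@H]2O)ccc1O | target

**Step count**

Total: 10 steps. Longest linear sequence: 8 steps (steps 1, 2, 3, 4, 7, 8, 9, 10).

**Steps most likely to fail**

Step 9 (the proposed new method). What may go wrong:
- The quinone methide may lose the C3 proton and isomerise to the 4'-hydroxy-α-silyloxychalcone, which erases C3.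
- Acetate may leave by a base-induced E1cB path before the phenoxide-driven ionisation.
- The C3 silyl group may be lost or shifted early, followed by acetyl transfer.
- Trans selectivity may be incomplete if the addition is not reversible under the conditions.

The fallback closes ring C by a stereospecific Mitsunobu displacement, which is known for dihydroflavonols. It sets out from 10 and 7 and comes back to the route at 19. Phenol 10 is converted with MOMCl and iPr2NEt into 3-geranyl-4-(methoxymethoxy)benzaldehyde F1, so that ring B carries no fluoride-labile group and cannot ionise. F1 is joined to 7 under the conditions of step 7 (through 12) to give the (2R,3S)-syn adduct F2, which is purified to a single diastereomer. TBAF/AcOH at –20 °C removes only the aryl silyl ether and gives the 2'-phenol F3. PPh3/DIAD in THF at 0 °C closes ring C with inversion at the benzylic carbon to give the (2R,3R)-3-O-TBS-4',5,7-tris-O-MOM dihydroflavonol F4. HF·pyridine gives the 3-hydroxy compound F5, and HCl in MeOH removes the three MOM groups to give 19.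

Step 7. What may go wrong: enolisation of the doubly ortho-substituted aryl ketone by the bulky Ipc2BOTf may be slow, and the Ipc ligands may give insufficient (or the unexpected sense of) enolate-face selectivity, so that C3 of the target is not obtained enantiopure.

The fallback replaces reagent control by resolution. It sets out from 7 and 11 and comes back to the route at 16 (and so at 18). Ketone 7 is enolised with Bu2BOTf/iPr2NEt to the dibutylboron enolate F6 (not isolated), which adds to 11 to give the racemic syn aldol, that is 13 together with its (2S,3R) enantiomer F7. The mixture is esterified with (1S)-camphanic chloride (pyridine, DMAP) to the camphanate of 13, F8, and the diastereomeric camphanate of F7, F9, which are separated by chromatography or crystallisation. F8 is then submitted to the conditions of step 9: fluoride gives the bis-phenol camphanate F10 (not isolated), which expels camphanate instead of acetate and so gives quinone methide 16 and, from there, 17 and 18.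

Step 3. What may go wrong: the second deprotonation may be incomplete, the enolate may add to the sulfonimine by-product, and the product may be oxidised further.

The fallback introduces the oxygen by halogenation and substitution instead of enolate oxidation. It sets out from 4 and comes back to the route at 6. TBSOTf/Et3N converts 4 into the aryl TBS ether/TBS enol ether F11. NBS in THF at –78 °C gives the α-bromo ketone F12, where the enol ether should react far faster than the trisubstituted alkene or the arene. CsOAc in DMF gives the α-acetoxy ketone F13, and K2CO3 in MeOH at 0 °C removes the acetate and the aryl silyl group to give 6.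

**Further compounds**

F1 | step 9 | 3-geranyl-4-(methoxymethoxy)benzaldehyde | O=Cc1ccc(OCOC)c(C/C=C(\C)CCC=C(C)C)c1
F2 | step 9 | (2R,3S)-syn aldol adduct of 7 and F1 | c1c(C/C=C(\C)CCC=C(C)C)c(OCOC)ccc1[C@H](O)[C@@H](O[Si](C)(C)C(C)(C)C)C(=O)c1c(O[Si](C)(C)C(C)(C)C)c(CC=C(C)C)c(OCOC)cc1OCOC
F3 | step 9 | 2'-phenol from F2 (aryl silyl ether removed) | c1c(C/C=C(\C)CCC=C(C)C)c(OCOC)ccc1[C@H](O)[C@@H](O[Si](C)(C)C(C)(C)C)C(=O)c1c(O)c(CC=C(C)C)c(OCOC)cc1OCOC
F4 | step 9 | (2R,3R)-3-(TBS-oxy)-2-[3-geranyl-4-(methoxymethoxy)phenyl]-5,7-bis(methoxymethoxy)-8-prenylchroman-4-one | c1c(C/C=C(\C)CCC=C(C)C)c(OCOC)ccc1[C@H]2Oc3c(CC=C(C)C)c(OCOC)cc(OCOC)c3C(=O)[C@@H]2O[Si](C)(C)C(C)(C)C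
F5 | step 9 | (2R,3R)-3-hydroxy-2-[3-geranyl-4-(methoxymethoxy)phenyl]-5,7-bis(methoxymethoxy)-8-prenylchroman-4-one | c1c(C/C=C(\C)CCC=C(C)C)c(OCOC)ccc1[C@H]2Oc3c(CC=C(C)C)c(OCOC)cc(OCOC)c3C(=O)[C@@H]2O
F6 | step 7 | (Z)-dibutylboron enolate of 7 (not isolated) | CC(C)(C)[Si](C)(C)O/C=C(\OB(CCCC)CCCC)c1c(O[Si](C)(C)C(C)(C)C)c(CC=C(C)C)c(OCOC)cc1OCOC
F7 | step 7 | (2S,3R)-syn aldol adduct, enantiomer of 13 | c1c(C/C=C(\C)CCC=C(C)C)c(O[Si](C)(C)C(C)(C)C)ccc1[C@@H](O)[C@H](O[Si](C)(C)C(C)(C)C)C(=O)c1c(O[Si](C)(C)C(C)(C)C)c(CC=C(C)C)c(OCOC)cc1OCOC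
F8 | step 7 | (1S)-camphanate of 13 | c1c(C/C=C(\C)CCC=C(C)C)c(O[Si](C)(C)C(C)(C)C)ccc1[C@H](OC(=O)[C@@]12CC[C@@](C)(C(=O)O1)C2(C)C)[C@@H](O[Si](C)(C)C(C)(C)C)C(=O)c1c(O[Si](C)(C)C(C)(C)C)c(CC=C(C)C)c(OCOC)cc1OCOC
F9 | step 7 | (1S)-camphanate of F7 (diastereomer, removed) | c1c(C/C=C(\C)CCC=C(C)C)c(O[Si](C)(C)C(C)(C)C)ccc1[C@@H](OC(=O)[C@@]12CC[C@@](C)(C(=O)O1)C2(C)C)[C@H](O[Si](C)(C)C(C)(C)C)C(=O)c1c(O[Si](C)(C)C(C)(C)C)c(CC=C(C)C)c(OCOC)cc1OCOC
F10 | step 7 | bis-phenol camphanate from F8 (not isolated) | c1c(C/C=C(\C)CCC=C(C)C)c(O)ccc1[C@H](OC(=O)[C@@]12CC[C@@](C)(C(=O)O1)C2(C)C)[C@@H](O[Si](C)(C)C(C)(C)C)C(=O)c1c(O)c(CC=C(C)C)c(OCOC)cc1OCOC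
F11 | step 3 | tert-butyl({1-[2-(TBS-oxy)-4,6-bis(methoxymethoxy)-3-prenylphenyl]ethenyl}oxy)dimethylsilane | C=C(O[Si](C)(C)C(C)(C)C)c1c(O[Si](C)(C)C(C)(C)C)c(CC=C(C)C)c(OCOC)cc1OCOC
F12 | step 3 | 2-bromo-1-[2-(TBS-oxy)-4,6-bis(methoxymethoxy)-3-prenylphenyl]ethan-1-one | BrCC(=O)c1c(O[Si](C)(C)C(C)(C)C)c(CC=C(C)C)c(OCOC)cc1OCOC
F13 | step 3 | 2-oxo-2-[2-(TBS-oxy)-4,6-bis(methoxymethoxy)-3-prenylphenyl]ethyl acetate | CC(=O)OCC(=O)c1c(O[Si](C)(C)C(C)(C)C)c(CC=C(C)C)c(OCOC)cc1OCOC
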